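## Retrosynthetic overview
1. Target 14 comes from chloride 13 by loss of HCl (C11–Cl is a masked isopropenyl group). The C10–H bond of 13 comes from conjugate reduction of diester enone 12.
2. Key disconnection: C8–O and C9–O. Both carbinol C–O bonds and the C9 ester arise in one flask by α-face syn-hydroxyacyloxylation of the γ,δ-olefin of chloro dienone 7. The C8 ester is added afterwards.
3. Dienone 7 comes from diketone 4 by cyclobutane scission (frees ring B, installs C11–Cl), aldol condensation (closes ring A) and dehydrogenation.
4. Diketone 4 comes from 3-methylnopinone 2 and (E)-pent-3-en-2-one 3 by Michael addition (C4–C5 bond). Ketone 2 comes from (+)-nopinone 1 and MeI.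
5. Ring order: ring B is carried in from nopinone, and ring A is closed in step 3.

Assumption: eremophilane numbering (C1–C15) is used for all bicyclic compounds. β is the face carrying the C14 and C15 methyl groups and the C7 side chain (4β,5β-dimethyl and 7β side chain throughout), and α is the opposite face. (+)-Nopinone is bought as such; it is the bulk ozonolysis product of (−)-β-pinene.

## Route

Step 1
Reactants: 1 (1R,5S)-(+)-nopinone
Product: 2 (1R,3S,5S)-3,6,6-trimethylbicyclo[3.1.1]heptan-2-one (3-methyl trans to the gem-dimethyl bridge)
Conditions: LiN(iPr)2, THF, −78 °C; MeI, −78 to 0 °C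
Reagents that add atoms: iodomethane, CI
Why: Kinetic enolate alkylation, in which only C3 can be deprotonated because C1 is a bridgehead and MeI enters anti to the gem-dimethyl bridge; this centre is planarised again in step 2.

Step 2
Reactants: 2 (1R,3S,5S)-3,6,6-trimethylbicyclo[3.1.1]heptan-2-one; 3 (E)-pent-3-en-2-one
Product: 4 (1R,3R,5R)-3,6,6-trimethyl-3-[(2S)-4-oxopentan-2-yl]bicyclo[3.1.1]heptan-2-one
Conditions: KOt-Bu (0.2 equiv), t-BuOH–THF, 0 °C, slow addition of 3 (1.5 equiv)
Reagents that add atoms: none
Why: Base-catalysed Michael addition (first half of a Robinson annulation), in which the only possible enolate of 2 takes up the enone on the face away from the gem-dimethyl bridge, so that C14 ends syn to that bridge (the future C7 side chain) and quaternary C5 is set, while the closed, metal-bridged transition state of an (E)-enone gives the cis-vicinal C4/C5 dimethyl array familiar from classical eremophilane annulations.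

Step 3
Reactants: 4 (1R,3R,5R)-3,6,6-trimethyl-3-[(2S)-4-oxopentan-2-yl]bicyclo[3.1.1]heptan-2-one
Product: 7 11-chloroeremophila-1(10),8-dien-2-one, via chloro diketone 5 (not isolated), via chloro enone 6 (not isolated)
Conditions: HCl (g), AcOH–1,4-dioxane, rt; then DDQ (1.1 equiv), rt
Reagents that add atoms: hydrogen chloride, Cl
Why: Acid-triggered cyclobutane scission next to the protonated C10 ketone gives the tertiary C11 cation, which chloride traps (masking the isopropenyl group and leaving C7 untouched), an acid-catalysed aldol condensation then closes ring A, and DDQ dehydrogenation of the acid-generated heteroannular dienol gives the linear dienone, as in the HCl/DDQ conversion of 4-en-3-ones into 4,6-dien-3-ones.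

Step 4
Reactants: 7 11-chloroeremophila-1(10),8-dien-2-one; 8 3-methylbut-2-enoyl chloride
Product: 10 11-chloro-8α-hydroxy-9α-(3-methylbut-2-enoyloxy)eremophil-1(10)-en-2-one, via enone diol 9 (not isolated)
Conditions: OsO4 (2 mol %), 10-hydroxy-10H-dibenzo[b,e][1,4]oxaborinine (10 mol %), N-methylmorpholine N-oxide monohydrate (1.1 equiv), CH2Cl2–MeCN, 0 °C to rt; then 8 (1.1 equiv), −20 °C; aq. Na2SO3 work-up
Reagents that add atoms: N-methylmorpholine N-oxide (one O), C[N+]1([O-])CCOCC1; water (one O, supplied as the hydrate), O
Why: Proposed new method: a one-flask osmium/borinic acid relay syn-hydroxyacyloxylation, in which octavalent osmium tetroxide adds suprafacially (3+2) to the γ,δ-olefin from the α face, because in the flat Δ1(10)-enone framework the axial C14 methyl and the C7 side chain close the β face, and this sets C8 and C9; the oxidation-resistant cyclic diarylborinic acid is meant to play two roles, first taking the glycolate over from hexavalent osmium by Os–O/B–O exchange (as arylboronic acids do in anhydrous osmylations) so that the hindered osmate turns over on the hydrate water alone, then holding the cis-diol as a tetracoordinate borinate whose more exposed, equatorial, allylic O9 attacks acyl chloride 8 while the N-methylmorpholine released from the oxidant takes up HCl, so that no strong base is present (no vinylketene from 8, no loss of HCl from C11) and the C9 ester is regiodefined; the closest known reactions are the Upjohn dihydroxylation with boronic acid capture and the borinic acid catalysed site-selective acylation of cis-1,2-diols, which have not been merged or applied to a dienone.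

Step 5
Reactants: 10 11-chloro-8α-hydroxy-9α-(3-methylbut-2-enoyloxy)eremophil-1(10)-en-2-one; 11 (E)-2-methylbut-2-enoyl chloride
Product: 12 11-chloro-9α-(3-methylbut-2-enoyloxy)-8α-[(E)-2-methylbut-2-enoyloxy]eremophil-1(10)-en-2-one
Conditions: 11 (1.5 equiv), pyridine (3 equiv), DMAP (0.1 equiv), CH2Cl2, 0 °C
Reagents that add atoms: none
Why: Nucleophile-catalysed O-acylation of the only remaining hydroxyl on the open α face, which leaves C8 unchanged and uses the thermodynamically stable (E)-acyl geometry.

Step 6
Reactants: 12 11-chloro-9α-(3-methylbut-2-enoyloxy)-8α-[(E)-2-methylbut-2-enoyloxy]eremophil-1(10)-en-2-one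
Product: 13 11-chloro-9α-(3-methylbut-2-enoyloxy)-8α-[(E)-2-methylbut-2-enoyloxy]-10βH-eremophilan-2-one
Conditions: [(Ph3P)CuH]6 (5 mol %), (EtO)2MeSiH (2 equiv), t-BuOH (2 equiv), toluene, 0 °C to rt
Reagents that add atoms: none
Why: Monovalent copper hydride conjugate reduction, in which the ketone-conjugated, strained Δ1(10) olefin is a much better acceptor than the two trisubstituted enoates and hydride enters C10 on the β face (syn to the angular methyl, as nucleophiles do with 4a-methyl octalones), because the axial C8 ester covers the α face and only β attack lets ring B flip into the cis-decalin and release the C14/C7 syn-axial strain; t-BuOH protonates the copper enolate.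

Step 7
Reactants: 13 11-chloro-9α-(3-methylbut-2-enoyloxy)-8α-[(E)-2-methylbut-2-enoyloxy]-10βH-eremophilan-2-one
Product: 14 9α-(3-methylbut-2-enoyloxy)-8α-[(E)-2-methylbut-2-enoyloxy]-10βH-eremophil-11-en-2-one, (4S,5R,7R,8R,9S,10S), the target
Conditions: NaOAc (5 equiv), AcOH, 90 °C
Reagents that add atoms: none
Why: Acetate-buffered E1-type dehydrochlorination, the protocol used for nootkatone-type hydrochlorides, in which the C11 cation loses one of six methyl protons rather than the single hindered H7, whose loss would give a tetrasubstituted olefin with strong allylic strain against the equatorial C8 ester; no stereocentre is touched.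

## Compound list
1 | (1R,5S)-(+)-nopinone (6,6-dimethylbicyclo[3.1.1]heptan-2-one) | O=C1CC[C@H]2C[C@@H]1C2(C)C | starting material
2 | (1R,3S,5S)-3,6,6-trimethylbicyclo[3.1.1]heptan-2-one | O=C1[C@@H](C)C[C@H]2C[C@@H]1C2(C)C | intermediate
3 | (E)-pent-3-en-2-one | C/C=C/C(C)=O | starting material
4 | (1R,3R,5R)-3,6,6-trimethyl-3-[(2S)-4-oxopentan-2-yl]bicyclo[3.1.1]heptan-2-one | O=C1[C@@](C)([C@@H](C)CC(C)=O)C[C@H]2C[C@@H]1C2(C)C | intermediate
5 | (2R,4R)-4-(2-chloropropan-2-yl)-2-methyl-2-[(2S)-4-oxopentan-2-yl]cyclohexan-1-one (chloro diketone) | CC(C)(Cl)[C@H]1C[C@](C)([C@@H](C)CC(C)=O)C(=O)CC1 | intermediate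
6 | 11-chloroeremophil-1(10)-en-2-one, (4S,4aR,6R)-6-(2-chloropropan-2-yl)-4,4a-dimethyl-4,4a,5,6,7,8-hexahydronaphthalen-2(3H)-one (chloro enone) | CC(C)(Cl)[C@H]1C[C@@]2(C)C(=CC(=O)C[C@@H]2C)CC1 | intermediate
7 | 11-chloroeremophila-1(10),8-dien-2-one, (4S,4aR,6S)-6-(2-chloropropan-2-yl)-4,4a-dimethyl-4,4a,5,6-tetrahydronaphthalen-2(3H)-one | CC(C)(Cl)[C@H]1C[C@@]2(C)C(=CC(=O)C[C@@H]2C)C=C1 | intermediate
8 | 3-methylbut-2-enoyl chloride (senecioyl chloride) | CC(C)=CC(=O)Cl | starting material
9 | 11-chloro-8α,9α-dihydroxyeremophil-1(10)-en-2-one (enone diol) | CC(C)(Cl)[C@H]1C[C@@]2(C)C(=CC(=O)C[C@@H]2C)[C@H](O)[C@@H]1O | intermediate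
10 | 11-chloro-8α-hydroxy-9α-(3-methylbut-2-enoyloxy)eremophil-1(10)-en-2-one | CC(C)(Cl)[C@H]1C[C@@]2(C)C(=CC(=O)C[C@@H]2C)[C@H](OC(=O)C=C(C)C)[C@@H]1O | intermediate
11 | (E)-2-methylbut-2-enoyl chloride (tigloyl chloride) | ClC(=O)/C(C)=C/C | starting material
12 | 11-chloro-9α-(3-methylbut-2-enoyloxy)-8α-[(E)-2-methylbut-2-enoyloxy]eremophil-1(10)-en-2-one | CC(C)(Cl)[C@H]1C[C@@]2(C)C(=CC(=O)C[C@@H]2C)[C@H](OC(=O)C=C(C)C)[C@@H]1OC(=O)/C(C)=C/C | intermediate
13 | 11-chloro-9α-(3-methylbut-2-enoyloxy)-8α-[(E)-2-methylbut-2-enoyloxy]-10βH-eremophilan-2-one | CC(C)(Cl)[C@H]1C[C@@]2(C)[C@H](CC(=O)C[C@@H]2C)[C@H](OC(=O)C=C(C)C)[C@@H]1OC(=O)/C(C)=C/C | intermediate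
14 | 9α-(3-methylbut-2-enoyloxy)-8α-[(E)-2-methylbut-2-enoyloxy]-10βH-eremophil-11-en-2-one | C=C(C)[C@H]1C[C@@]2(C)[C@H](CC(=O)C[C@@H]2C)[C@H](OC(=O)C=C(C)C)[C@@H]1OC(=O)/C(C)=C/C | target

## Step count and risks
Total step count: 7. Longest linear sequence: 7 (1 to 14).

**Step 2.** This is the weakest classical step. A tetrasubstituted, neopentyl-type enolate must add to a β-substituted, enolisable enone. Retro-Michael reaction, enone oligomerisation and erosion of the C4 selectivity are all possible. The fallback switches from donor activation to acceptor activation. Setting out from 2, TMSOTf/Et3N gives the trimethylsilyl enol ether of 2 F1. A Mukaiyama–Michael addition of this neutral nucleophile to 3 under TiCl4 (CH2Cl2, −78 °C) is irreversible. It still occurs anti to the gem-dimethyl bridge, and the pinane cage tolerates these conditions. Aqueous work-up comes back to the route at 4.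

**Step 4.** This is the proposed new step, and it can fail in three ways:
- The N-oxide may oxidise the borinic acid.
- The Os-to-B glycolate hand-over may bring no rate gain.
- Acylation in the spent osmylation mixture may be unselective.

The fallback uses only known chemistry and a different source of regiocontrol. Setting out from 7, a citric-acid-buffered Upjohn dihydroxylation (OsO4 cat., N-methylmorpholine N-oxide, t-BuOH–H2O) gives diol 9, now isolated. Bu2SnO (MeOH, 65 °C, then evaporation) converts it into the 8α,9α-O-dibutylstannylene acetal of 9 F2. This acetal is acylated by 8 (CH2Cl2, 0 °C) at the equatorial O9 and comes back to the route at 10.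

**Step 6.** This step can fail by sluggish hydride transfer to the hindered C10, by competing reduction of the tiglate, or by α attack giving the trans-decalin. The fallback replaces kinetic, polar hydride delivery by radical hydrogen-atom-transfer hydrogenation under thermodynamic stereocontrol. Setting out from 12, Mn(dpm)3 (10 mol %), PhSiH3 and t-BuOOH in i-PrOH at rt saturate the C1–C10 olefin through radical intermediates. This type of reduction gives the more stable ring fusion, which here is clearly the cis-decalin because only it allows an equatorial C7 side chain. The sequence comes back to the route at 13 and makes no compound outside the list (F0).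

Further compounds
F1 | step 2 | [(1R,5R)-3,6,6-trimethylbicyclo[3.1.1]hept-2-en-2-yl]oxy(trimethyl)silane | C[Si](C)(C)OC1=C(C)C[C@H]2C[C@@H]1C2(C)C
F2 | step 4 | 8α,9α-O-dibutylstannylene acetal of 11-chloro-8α,9α-dihydroxyeremophil-1(10)-en-2-one | CC(C)(Cl)[C@H]1C[C@@]2(C)C(=CC(=O)C[C@@H]2C)[C@H](O3)[C@@H]1O[Sn]3(CCCC)CCCC
F0 | step 6 | none | none
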